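**Plan**

- Retrosynthetic cuts, in order: the ester O–C bond to the C18 chain; the arene C1–C6 bond, which unfolds the benzene ring into a 3-methoxy-4-pyrone; the aryl C1–CH2 bond of the side chain (in the pyrone, ring-methyl carbon to acrylate beta-carbon); the O–CH3 bond of the methyl ether.
- Enabling feature: with the arene numbered C1 (chain), C2 (OH), C3 (OMe), C4 (OH), C5 (H), C6 (H), the row C2–C6 with its three oxygens is C2–C6 of O-methylmaltol and C1 is that pyrone's 2-methyl carbon. Only the C1–C6 bond separates the heterocycle from the arene.
- Forward: maltol is O-methylated, its 2-methyl group is extended with tert-butyl acrylate, and the ester is cleaved. Methoxide then opens the pyrone and the chain recloses through C1 onto C6 to give the benzene ring, the only ring of the target. The carboxylate is finally alkylated with 1-bromooctadecane.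
- Change from the classical aqueous-alkali opening: dry NaOMe is used so that C6 is held as a beta-methoxyenone carbon and cannot be lost as formate.
- Stereochemistry: the target has no stereocentre and no stereogenic double bond, so nothing has to be controlled.

Key step: step 4

Remark: the arene numbering above is also used for the pyrone and the open chain (pyrone C2–C6 = arene C2–C6; the side-chain methylene next to the ring = C1). The transient open-chain intermediate of the key step is drawn as its E enone without configuration at the enolised methoxy-bearing carbon, since both features vanish on ring closure.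

**Route**

Step 1
Reactants: 1 maltol (3-hydroxy-2-methyl-4H-pyran-4-one); 2 iodomethane
Product: 3 3-methoxy-2-methyl-4H-pyran-4-one
Conditions: MeI (1.5 equiv), K2CO3 (1.5 equiv), acetone, 56 °C
Reagents that add atoms: iodomethane 2, CI (also listed as reactant)
Why: Williamson-type SN2 O-methylation of the acidic enolic 3-OH, which carbonate ionises while the pyrone carbonyl oxygen stays unreactive, so only the methyl ether should form.

Step 2
Reactants: 3 3-methoxy-2-methyl-4H-pyran-4-one; 4 tert-butyl acrylate
Product: 6 tert-butyl 4-(3-methoxy-4-oxo-4H-pyran-2-yl)butanoate, via lithium dienolate 5 (not isolated)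
Conditions: 3 (1.3 equiv), LiN(SiMe3)2 (1.3 equiv), THF, −78 °C, 30 min; then 4 (1.0 equiv) added slowly, −78 °C; AcOH quench at −78 °C
Reagents that add atoms: tert-butyl acrylate 4, C=CC(=O)OC(C)(C)C (also listed as reactant)
Why: The 2-methyl group is the vinylogous alpha position of the pyrone carbonyl, so the amide base should deprotonate it, and the dienolate 5 should add through its exocyclic carbon to the acrylate in a Michael addition, the bulky tert-butyl ester and the low temperature holding back 1,2-attack and further acrylate uptake.

Step 3
Reactants: 6 tert-butyl 4-(3-methoxy-4-oxo-4H-pyran-2-yl)butanoate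
Product: 7 4-(3-methoxy-4-oxo-4H-pyran-2-yl)butanoic acid
Conditions: CF3CO2H/CH2Cl2 (1:3), 0 °C to rt
Reagents that add atoms: none
Why: Acidolysis of the tert-butyl ester through the tert-butyl cation with loss of 2-methylpropene, under which the pyrone is only protonated reversibly and its enol ether is untouched.

Step 4
Reactants: 7 4-(3-methoxy-4-oxo-4H-pyran-2-yl)butanoic acid
Product: 9 3-(2,4-dihydroxy-3-methoxyphenyl)propanoic acid, via open-chain methoxyenone diketonate 8 (not isolated)
Conditions: NaOMe (5 equiv), dry degassed MeOH (0.05 M), 65 °C, Ar; then 1 M HCl to pH 3, 0 °C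
Reagents that add atoms: none
Why: Proposed new method: methoxide should add to C6, the only unsubstituted position next to the ring oxygen, and the ring should open by departure of the C2 enolate oxygen to the diketonate 8, whose C6 is fixed as a beta-methoxyenone carbon that cannot rest as an enolate or leave as formate, while the absence of water keeps any retro-Claisen cut a reversible ester-forming equilibrium. Further deprotonation at the side-chain methylene C1 (the terminal carbon of the 1,3-diketone dianion) should let C1 attack C6 in a 6-(enolendo)-endo-trig addition–elimination, equally a six-electron closure of the C1=C2–C3=C4–C5=C6 trienolate, after which methoxide leaves and enolisation at C2 and C4 gives the benzene ring, so that 7 and 9 are isomers and the base is returned. The closest known reaction types are the base-induced passage of 2,6-dialkyl-4-pyrones through open 1,3,5-triketones into 5-alkylresorcinols, the conversion of 2-alkylpyrylium salts into phenols by hydroxide, and the displacement of the alkoxy group of beta-alkoxyvinyl ketones by carbanions; such a sequence is not established for a 3-alkoxy-4-pyrone with a free 6-position. No stereocentre is formed. The step needs attack at C6 and not at C2 (C2 is flanked by the chain and the methoxy group, and addition there is reversible and leads nowhere), closure through carbon and not oxygen (closure through the C2 oxygen merely returns 7, whereas aromatisation is irreversible) and C1 as the only carbanion that closes (C3 would form a four-membered ring, C5 is vinylic in 8), with the carboxylate as a spectator.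

Step 5
Reactants: 9 3-(2,4-dihydroxy-3-methoxyphenyl)propanoic acid; 10 1-bromooctadecane
Product: 11 octadecyl 3-(2,4-dihydroxy-3-methoxyphenyl)propanoate
Conditions: KHCO3 (1.2 equiv), 10 (1.1 equiv), DMF, 60 °C
Reagents that add atoms: 1-bromooctadecane 10, CCCCCCCCCCCCCCCCCCBr (also listed as reactant)
Why: Chemoselective SN2 O-alkylation of the carboxylate, since hydrogencarbonate ionises the carboxylic acid but not the phenols, and the non-acidic medium should keep the ortho-hydroxy acid from closing to its lactone.

**Compound list**

1 | maltol (3-hydroxy-2-methyl-4H-pyran-4-one) | CC1=C(O)C(=O)C=CO1 | starting material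
2 | iodomethane | CI | starting material
3 | 3-methoxy-2-methyl-4H-pyran-4-one | COC1=C(C)OC=CC1=O | intermediate
4 | tert-butyl acrylate (tert-butyl prop-2-enoate) | C=CC(=O)OC(C)(C)C | starting material
5 | lithium 3-methoxy-2-methylidene-2H-pyran-4-olate (lithium dienolate of 3, not isolated) | [Li+].[O-]C1=C(OC)C(=C)OC=C1 | intermediate
6 | tert-butyl 4-(3-methoxy-4-oxo-4H-pyran-2-yl)butanoate | COC1=C(CCCC(=O)OC(C)(C)C)OC=CC1=O | intermediate
7 | 4-(3-methoxy-4-oxo-4H-pyran-2-yl)butanoic acid | COC1=C(CCCC(=O)O)OC=CC1=O | intermediate
8 | (E)-6,9-dimethoxy-5,7-dioxonon-8-enoic acid, present in the flask as its sodium diketonate carboxylate (not isolated; methoxy-bearing carbon between the ketones enolised, no fixed configuration) | CO/C=C/C(=O)C(OC)C(=O)CCCC(=O)O | intermediate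
9 | 3-(2,4-dihydroxy-3-methoxyphenyl)propanoic acid | O=C(O)CCc1ccc(O)c(OC)c1O | intermediate
10 | 1-bromooctadecane | CCCCCCCCCCCCCCCCCCBr | starting material
11 | octadecyl 3-(2,4-dihydroxy-3-methoxyphenyl)propanoate | CCCCCCCCCCCCCCCCCCOC(=O)CCc1ccc(O)c(OC)c1O | target

**Summary and risks**

Total step count: 5. Longest linear sequence: 5 steps (from maltol 1).

Steps most likely to fail:

Step 4 (new ring transformation). Once methoxide has opened the ring, the chain may re-close through oxygen faster than C1 is deprotonated, may fragment by attack of methoxide on the diketone, or may condense between molecules. The fallback uses known chemistry and buys the arene instead of building it; it sets out from tert-butyl acrylate 4 and returns at acid 9.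
- Commercial 2-methoxyresorcinol (COc1c(O)cccc1O) would be benzylated on both phenols (BnBr, K2CO3, DMF) to 1,3-bis(benzyloxy)-2-methoxybenzene F1.
- N-Iodosuccinimide (1.0 equiv, cat. CF3CO2H, MeCN) would iodinate the position ortho and para to the benzyloxy groups to give 1,3-bis(benzyloxy)-4-iodo-2-methoxybenzene F2.
- A Mizoroki–Heck reaction with 4 (Pd(OAc)2, P(o-tol)3, Et3N, DMF, 90 °C) would give tert-butyl (E)-3-[2,4-bis(benzyloxy)-3-methoxyphenyl]prop-2-enoate F3.
- Hydrogenation over Pd/C (H2, EtOAc/EtOH) would saturate the alkene and remove both benzyl groups to give tert-butyl 3-(2,4-dihydroxy-3-methoxyphenyl)propanoate F4.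
- Brief CF3CO2H/CH2Cl2 at 0 °C, as in step 3, would deliver acid 9.

Step 2 (lateral Michael addition). The ester enolate formed in the addition may take up more acrylate (oligomerisation), or proton exchange may create the lateral anion of 6, which adds a second acrylate. The fallback sets out from 3 (through dienolate 5) and returns at acid 7, so that step 3 is skipped.
- Dienolate 5 would be alkylated with allyl bromide (C=CCBr; THF, −78 to 0 °C) to 2-(but-3-en-1-yl)-3-methoxy-4H-pyran-4-one F5.
- Anti-Markovnikov hydroboration with 9-borabicyclo[3.3.1]nonane and oxidation with NaBO3·4H2O would give 2-(4-hydroxybutyl)-3-methoxy-4H-pyran-4-one F6.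
- Oxidation of the primary alcohol with TEMPO (cat.)/PhI(OAc)2 in MeCN/H2O would give acid 7.

Step 5 (esterification). Alkylation may spill over to the phenolic oxygens, the waxy bromide may react sluggishly, or the hydroxy acid may close to its lactone before it is alkylated. The fallback makes the lactone the intermediate; it sets out from 9 and returns at target 11.
- Acid 9 would be closed deliberately (TsOH cat., toluene, reflux with removal of water) to 7-hydroxy-8-methoxy-3,4-dihydro-2H-chromen-2-one F7.
- The aryl lactone would be opened by acyl transfer to sodium octadecan-1-olate (octadecan-1-ol, CCCCCCCCCCCCCCCCCCO, with NaH, THF, 0 °C; 2.2 equiv, one consumed by the free phenol). Release of the phenoxide drives the opening, and a cold AcOH quench should give 11.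

Further compounds
F1 | step 4 | 1,3-bis(benzyloxy)-2-methoxybenzene | COc1c(OCc2ccccc2)cccc1OCc1ccccc1
F2 | step 4 | 1,3-bis(benzyloxy)-4-iodo-2-methoxybenzene | COc1c(OCc2ccccc2)ccc(I)c1OCc1ccccc1
F3 | step 4 | tert-butyl (E)-3-[2,4-bis(benzyloxy)-3-methoxyphenyl]prop-2-enoate | COc1c(OCc2ccccc2)ccc(/C=C/C(=O)OC(C)(C)C)c1OCc1ccccc1
F4 | step 4 | tert-butyl 3-(2,4-dihydroxy-3-methoxyphenyl)propanoate | COc1c(O)ccc(CCC(=O)OC(C)(C)C)c1O
F5 | step 2 | 2-(but-3-en-1-yl)-3-methoxy-4H-pyran-4-one | C=CCCC1=C(OC)C(=O)C=CO1
F6 | step 2 | 2-(4-hydroxybutyl)-3-methoxy-4H-pyran-4-one | OCCCCC1=C(OC)C(=O)C=CO1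
F7 | step 5 | 7-hydroxy-8-methoxy-3,4-dihydro-2H-chromen-2-one | COc1c(O)ccc2CCC(=O)Oc12
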